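| setting | ash | alder | flask |
|---|---|---|---|
| starting material | 17 mM | 11 mM | 17 mM |
| remark | the very flask that is asked about, followed so far | run made earlier |  |
| time |  |  | 12 min |

ash run (percent of the starting material charged)

| time / s | product / % |
|---|---|
| 10.0 | 0 |
| 15.0 | 1 |
| 25.0 | 2 |
| 40.0 | 9 |
| 60.0 | 7 |

alder run (percent of the starting material charged)

| time / min | product / % |
|---|---|
| 1.00 | 10 |
| 1.33 | 13 |
| 2.00 | 20 |
| 3.00 | 28 |
| 5.00 | 41 |
| 8.00 | 56 |
| 12.0 | 72 |

(each reading ± 2 percentage points)

- amount of product in percent of the starting material charged, at 40 s, 3.0 min and 12 min

1. I began with the easy step, the last alder reading. Taken as one first-order step, 72% at 12.0 min gave 0.106 /min as the fraction of the unconverted charge turning to product per minute, my drain constant, an apparent first-order constant. It returned the alder run's first reading as 10.1% against 10%, and its reading at 3.00 min as 27.2% against 28%.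

2. A first-order step turns the same fraction of any charge. With this step on its own, my reckoning put product in the ash flask at 6.83% of the charge at 40 s, 27.3% at 3.0 min and 72.0% at 12 min.

3. The crystals added no correction to my reckoning, for they are counted in product, so passing between solution and solid leaves the total as it was.

4. The intermediate and the dormant form I treated as a correction, read from the ash run at its higher charge. Over its 5 readings the drain constant stood on average 1.3 percentage points above them, less than the scatter of 2 points on one reading. So I applied no correction and kept the numbers of step 2.

5. The forecast gave 5.5%, 24% and 67%, taking a lower constant of 0.095 per minute with a small lag, and allowing for “a little more material held dormant at higher concentration”. At 12 min it stood 5 points below my number.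

6. The ash flask gave 6.36%, 26.6% and 71.2%, which at 12 min was 4.2 points above the forecast and 0.8 points below my number.

    starting material ⇌ intermediate (K = 0.730, k = 0.200 /s)
    intermediate → product (k = 0.00530 /s)
    starting material ⇌ dormant form (K = 0.480, k = 0.310 /s)
    crystals ⇌ product, rate k4*(cs4 - [product]) while solid is left; crystals form when [product] > cs4 (solubility = 6.70 mM, k = 3.60 /s)

In the ash flask the backward turnover between starting material and intermediate was 98% of the forward one. The drain constant left 28.0% of the charge unconverted at 12 min, and the ash flask then held 13.1% starting material, 9.42% intermediate and 6.29% dormant form, together 28.8%. For the thin run, at twice the dilution, the drain constant again gives 72.0% at 12 min, and that run stood at 71.2%.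

(The earlier runs and the new flask come from a simulation from invented constants, and the scatter is random.)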